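**Plan**

1. Cuts: O1–C5 and C6–I are cut together (anti iodolactonisation of a 2-en-4-ynoic acid). The open chain O=C2–C3=C4–C5≡C6 is then traced back to a 2-furylcarbene, that is, to a furfural whose ring carbons are C2–C5 and whose CHO carbon is C6. The last cuts are C5–C6 (formylation) and C3–C1' (acylation), back to 3,4-dibromofuran.
2. Enabling feature: the butenolide ring holds C2 and C5 cis on the tetrasubstituted C3=C4 bond, and C5 carries one exocyclic carbon (C6). A furan ring holds the same four carbons cis, and a carbene at C6 unzips it to exactly this cis enyne carbonyl.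
3. Forward order: bought furan ring → acyl group at C3 → CHO at the ring C–H between O and C–Br → furan ring opened (key step) → butenolide ring closed last by 5-exo-dig attack of the carboxylate on the alkyne.
4. Stereochemistry: C1' (R) comes from a CBS reduction of the furyl ketone. The C3=C4 geometry is inherited from the furan ring. The (5E)-C5=C6 geometry comes from anti addition of O and I+ across the alkyne.

Key step: step 6

Remark: the SMILES is read as (5E) (iodine anti to O1, syn to C4–Br) and (1'R). Compounds 1 and 2 are taken as commercial.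

**Step 1**
Reactants: 1 3,4-dibromofuran; 2 N-methoxy-N-methylbutanamide
Product: 4 1-(4-bromofuran-3-yl)butan-1-one, via (4-bromofuran-3-yl)lithium 3 (not isolated)
Conditions: n-BuLi (1.0 equiv), Et2O, −78 °C; then 2, −78 → −40 °C; aq NH4Cl
Reagents that add atoms: none
Why: Bromine–lithium exchange on the symmetric dibromide gives a single 3-furyllithium that is stable at −78 °C, and its addition to the Weinreb amide stops at the chelated tetrahedral adduct, so the ketone is released only on work-up (Weinreb ketone synthesis).

**Step 2**
Reactants: 4 1-(4-bromofuran-3-yl)butan-1-one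
Product: 5 (1R)-1-(4-bromofuran-3-yl)butan-1-ol
Conditions: (S)-2-methyl-CBS-oxazaborolidine (0.15 equiv), BH3·SMe2, THF, −20 °C; MeOH quench
Reagents that add atoms: none
Why: Corey–Bakshi–Shibata reduction in which the ortho-brominated furyl group acts as the large group and n-propyl as the small group, so the (S)-catalyst should deliver hydride to the face that gives the (R)-carbinol, as with aryl n-alkyl ketones.

**Step 3**
Reactants: 5 (1R)-1-(4-bromofuran-3-yl)butan-1-ol
Product: 6 tert-butyl{[(1R)-1-(4-bromofuran-3-yl)butyl]oxy}dimethylsilane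
Conditions: TBSCl, imidazole, DMF, rt
Reagents that add atoms: tert-butyldimethylsilyl chloride, CC(C)(C)[Si](C)(C)Cl
Why: Standard silylation of a secondary alcohol; the bulky, non-coordinating ether removes the O–H that could trap the carbene of step 6 and shields the neighbouring ring C–H in step 4.

**Step 4**
Reactants: 6 tert-butyl{[(1R)-1-(4-bromofuran-3-yl)butyl]oxy}dimethylsilane
Product: 8 3-bromo-4-[(1R)-1-{[tert-butyl(dimethyl)silyl]oxy}butyl]furan-2-carbaldehyde, via 2-furyllithium 7 (not isolated)
Conditions: LDA (commercial solution, 1.1 equiv), THF, −78 °C; DMF, −78 → −40 °C; aq NH4Cl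
Reagents that add atoms: N,N-dimethylformamide, CN(C)C=O
Why: Amide-base deprotonation of a 3-bromofuran takes place at the α-position flanked by ring oxygen and bromine, whereas the other α-C–H is unactivated and hindered by the silyloxybutyl arm; the 2-furyllithium is then formylated by DMF at −78 °C, where halogen migration should not compete.

**Step 5**
Reactants: 8 3-bromo-4-[(1R)-1-{[tert-butyl(dimethyl)silyl]oxy}butyl]furan-2-carbaldehyde
Product: 9 N'-[(E)-{3-bromo-4-[(1R)-1-{[tert-butyl(dimethyl)silyl]oxy}butyl]furan-2-yl}methylidene]-4-methylbenzenesulfonohydrazide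
Conditions: TsNHNH2 (1.05 equiv), THF, rt
Reagents that add atoms: 4-methylbenzenesulfonohydrazide, Cc1ccc(cc1)S(=O)(=O)NN
Why: Uncatalysed condensation of an aromatic aldehyde with tosylhydrazide should give the hydrazone and leave the silyl ether and the ring bromide untouched.

**Step 6**
Reactants: 9 N'-[(E)-{3-bromo-4-[(1R)-1-{[tert-butyl(dimethyl)silyl]oxy}butyl]furan-2-yl}methylidene]-4-methylbenzenesulfonohydrazide
Product: 13 (2E)-3-bromo-2-[(1R)-1-{[tert-butyl(dimethyl)silyl]oxy}butyl]pent-2-en-4-ynal, via sodium hydrazonate 10 (not isolated), via furyldiazomethane 11 (not isolated), via furylcarbene 12 (not isolated)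
Conditions: NaH (1.05 equiv), THF, 0 °C; then slow addition to 1,4-dioxane at 95 °C (final 0.01 M), dark
Reagents that add atoms: none
Why: Aprotic Bamford–Stevens decomposition: the sodium hydrazonate 10 loses sulfinate to the furyldiazomethane 11, which loses N2 to the singlet 2-furylcarbene 12, and the carbene lone pair then expels the ring oxygen from the adjacent ring carbon while the furan π electrons shift, so that the C≡C, the C=C and the C=O of the enynal form in one fragmentation. The closest known reaction is the thermal conversion of furfural tosylhydrazone salts into cis-pent-2-en-4-ynal (furfurylidene ring-opening), here applied to a ring-substituted furfural. No ring is closed; the furan ring is opened, and since its two α-carbons were tied through oxygen on the same side of the C3=C4 bond, formyl and ethynyl must end cis, which delivers the tetrasubstituted bromoalkene as the single (2E) isomer without any selectivity being asked of a reagent. No stereocentre is formed, and the silyl-protected carbinol lies outside the reorganising atoms. The selectivity needed is fragmentation of the carbene over bimolecular loss of 11 or 12 (azine formation, dipolar addition to the product alkyne, X–H insertion); the very low barrier expected for the ring-opening, slow addition into hot dilute solution and the absence of any O–H should secure it. Dioxane keeps sodium sulfinate largely undissolved, which limits its conjugate attack on the β-bromo enal.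

**Step 7**
Reactants: 13 (2E)-3-bromo-2-[(1R)-1-{[tert-butyl(dimethyl)silyl]oxy}butyl]pent-2-en-4-ynal
Product: 14 (2E)-3-bromo-2-[(1R)-1-{[tert-butyl(dimethyl)silyl]oxy}butyl]pent-2-en-4-ynoic acid
Conditions: NaClO2, NaH2PO4, 2-methylbut-2-ene, t-BuOH/H2O, 0 °C → rt
Reagents that add atoms: sodium chlorite, [Na+].[O-]Cl=O
Why: Pinnick oxidation converts the non-enolisable enal into the acid under buffered conditions that should leave alkyne, vinyl bromide, silyl ether and double-bond geometry alone, the hypochlorous acid being taken up by the alkene scavenger.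

**Step 8**
Reactants: 14 (2E)-3-bromo-2-[(1R)-1-{[tert-butyl(dimethyl)silyl]oxy}butyl]pent-2-en-4-ynoic acid
Product: 15 (2E)-3-bromo-2-[(1R)-1-hydroxybutyl]pent-2-en-4-ynoic acid
Conditions: 48% aq HF/MeCN (1:19), 0 °C → rt
Reagents that add atoms: none
Why: Acidic fluoride cleavage of the secondary TBS ether is done at the robust acid stage so that the sensitive iodoalkene is made in the last step and needs no further handling; the freed hydroxyl sits trans to the alkyne and cannot cyclise onto it.

**Step 9**
Reactants: 15 (2E)-3-bromo-2-[(1R)-1-hydroxybutyl]pent-2-en-4-ynoic acid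
Product: 16 (5E)-4-bromo-3-[(1R)-1-hydroxybutyl]-5-(iodomethylidene)furan-2(5H)-one
Conditions: NIS (1.05 equiv), NaHCO3 (0.2 equiv), MeCN, 0 °C, dark; aq Na2S2O3
Reagents that add atoms: N-iodosuccinimide, O=C1CCC(=O)N1I
Why: Iodolactonisation of a (Z)-configured 2-en-4-ynoic acid: the carboxylate, held cis to the alkyne, attacks the internal carbon of the iodonium-activated triple bond in the 5-exo-dig mode and anti to iodine, which places I trans to O1 and so should give the (5E)-iodomethylidene lactone with the carbinol centre untouched.

**Compound list**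

1 | 3,4-dibromofuran | Brc1cocc1Br | starting material
2 | N-methoxy-N-methylbutanamide | CCCC(=O)N(C)OC | starting material
3 | (4-bromofuran-3-yl)lithium | [Li]c1cocc1Br | intermediate
4 | 1-(4-bromofuran-3-yl)butan-1-one | CCCC(=O)c1cocc1Br | intermediate
5 | (1R)-1-(4-bromofuran-3-yl)butan-1-ol | CCC[C@@H](O)c1cocc1Br | intermediate
6 | tert-butyl{[(1R)-1-(4-bromofuran-3-yl)butyl]oxy}dimethylsilane | CCC[C@@H](O[Si](C)(C)C(C)(C)C)c1cocc1Br | intermediate
7 | {3-bromo-4-[(1R)-1-{[tert-butyl(dimethyl)silyl]oxy}butyl]furan-2-yl}lithium | CCC[C@@H](O[Si](C)(C)C(C)(C)C)c1coc([Li])c1Br | intermediate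
8 | 3-bromo-4-[(1R)-1-{[tert-butyl(dimethyl)silyl]oxy}butyl]furan-2-carbaldehyde | CCC[C@@H](O[Si](C)(C)C(C)(C)C)c1coc(C=O)c1Br | intermediate
9 | N'-[(E)-{3-bromo-4-[(1R)-1-{[tert-butyl(dimethyl)silyl]oxy}butyl]furan-2-yl}methylidene]-4-methylbenzenesulfonohydrazide | CCC[C@@H](O[Si](C)(C)C(C)(C)C)c1coc(/C=N/NS(=O)(=O)c2ccc(C)cc2)c1Br | intermediate
10 | sodium salt of hydrazone 9 | CCC[C@@H](O[Si](C)(C)C(C)(C)C)c1coc(/C=N/[N-]S(=O)(=O)c2ccc(C)cc2)c1Br.[Na+] | intermediate
11 | tert-butyl{[(1R)-1-[4-bromo-5-(diazomethyl)furan-3-yl]butyl]oxy}dimethylsilane | CCC[C@@H](O[Si](C)(C)C(C)(C)C)c1coc(C=[N+]=[N-])c1Br | intermediate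
12 | {3-bromo-4-[(1R)-1-{[tert-butyl(dimethyl)silyl]oxy}butyl]furan-2-yl}carbene | CCC[C@@H](O[Si](C)(C)C(C)(C)C)c1coc([CH])c1Br | intermediate
13 | (2E)-3-bromo-2-[(1R)-1-{[tert-butyl(dimethyl)silyl]oxy}butyl]pent-2-en-4-ynal | CCC[C@@H](O[Si](C)(C)C(C)(C)C)/C(C=O)=C(\Br)C#C | intermediate
14 | (2E)-3-bromo-2-[(1R)-1-{[tert-butyl(dimethyl)silyl]oxy}butyl]pent-2-en-4-ynoic acid | CCC[C@@H](O[Si](C)(C)C(C)(C)C)/C(C(=O)O)=C(\Br)C#C | intermediate
15 | (2E)-3-bromo-2-[(1R)-1-hydroxybutyl]pent-2-en-4-ynoic acid | CCC[C@@H](O)/C(C(=O)O)=C(\Br)C#C | intermediate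
16 | (5E)-4-bromo-3-[(1R)-1-hydroxybutyl]-5-(iodomethylidene)furan-2(5H)-one | CCC[C@@H](O)C1=C(Br)/C(=C\I)OC1=O | target

**Totals**

Total step count: 9. Longest linear sequence: 9 steps (1 → 16).

**Steps most likely to fail**

Step 6. The diazo compound may be consumed bimolecularly (azine formation, dipolar addition to the alkyne of product already formed) before it loses nitrogen. Sulfinate may also add to the β-bromo enal, with loss of bromide or scrambling of the alkene geometry. The fallback keeps the furan as the cis template but opens it by oxidation instead of by a carbene; it sets out from alcohol 5 and comes back at acid 15. Dehydrogenative silylation of 5 with diethylsilane ([Ir(cod)OMe]2 cat., THF, rt) should give {[(1R)-1-(4-bromofuran-3-yl)butyl]oxy}diethylsilane F1. With [Ir(cod)OMe]2/1,10-phenanthroline and norbornene at 80 °C, hydroxyl-directed C–H silylation can only reach furan C2, since the other ortho position carries bromine. This should close F1 to the cyclic silyl ether (3R)-4-bromo-1,1-diethyl-3-propyl-1,3-dihydrofuro[2,3-c][1,2]oxasilole F2. Photooxygenation of this 2-silylfuran (O2, rose bengal, hν, CH2Cl2/MeOH, −78 °C; aqueous work-up) makes the silicon-bearing carbon the lactone carbonyl and should give 4-bromo-5-hydroxy-3-[(1R)-1-hydroxybutyl]furan-2(5H)-one F3. F3 is the ring form of the cis formyl acid with the aldehyde next to C–Br. Seyferth–Gilbert homologation of its open form with the Ohira–Bestmann reagent (K2CO3, MeOH, 0 °C → rt) should then give 15, which enters step 9 unchanged.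

Step 9. Closure may partly take the 6-endo course to the iodopyranone. The strained E-iodoalkene (iodine next to bromine) may also isomerise to the Z isomer through reversible addition of iodine-centred species or through light. The fallback separates ring closure from iodination; it sets out from 15 and comes back at 16. Mercuricyclisation of 15 (Hg(OCOCF3)2, CH2Cl2, 0 °C; then aq NaCl) is an anti oxymercuration with a strong 5-exo preference. It should give the isolable vinylmercurial (5E)-4-bromo-5-[(chloromercurio)methylidene]-3-[(1R)-1-hydroxybutyl]furan-2(5H)-one F4. Iododemercuration (I2, CH2Cl2, −20 °C, dark) proceeds with retention and should give 16.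

Step 2. Facial discrimination between n-propyl and the bromofuryl group may be incomplete, and a loss of enantiopurity here cannot be repaired later. The fallback replaces asymmetric reduction by enzymatic resolution; it sets out from ketone 4 and comes back at 5. NaBH4 in MeOH should give rac-1-(4-bromofuran-3-yl)butan-1-ol F5. Burkholderia cepacia lipase with vinyl acetate (MTBE, 30 °C) should acylate the R enantiomer to (1R)-1-(4-bromofuran-3-yl)butyl acetate F6 and leave (1S)-1-(4-bromofuran-3-yl)butan-1-ol F7, which can be re-oxidised to 4 and recycled. Methanolysis of F6 (K2CO3, MeOH) should give 5.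

**Further compounds**

F1 | step 6 | {[(1R)-1-(4-bromofuran-3-yl)butyl]oxy}diethylsilane | CCC[C@@H](O[SiH](CC)CC)c1cocc1Br
F2 | step 6 | (3R)-4-bromo-1,1-diethyl-3-propyl-1,3-dihydrofuro[2,3-c][1,2]oxasilole | CCC[C@H]1O[Si](CC)(CC)c2occ(Br)c12
F3 | step 6 | 4-bromo-5-hydroxy-3-[(1R)-1-hydroxybutyl]furan-2(5H)-one | CCC[C@@H](O)C1=C(Br)C(O)OC1=O
F4 | step 9 | (5E)-4-bromo-5-[(chloromercurio)methylidene]-3-[(1R)-1-hydroxybutyl]furan-2(5H)-one | CCC[C@@H](O)C1=C(Br)/C(=C\[Hg]Cl)OC1=O
F5 | step 2 | rac-1-(4-bromofuran-3-yl)butan-1-ol | CCCC(O)c1cocc1Br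
F6 | step 2 | (1R)-1-(4-bromofuran-3-yl)butyl acetate | CCC[C@@H](OC(C)=O)c1cocc1Br
F7 | step 2 | (1S)-1-(4-bromofuran-3-yl)butan-1-ol | CCC[C@H](O)c1cocc1Br
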